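**Retrosynthetic overview**
1. Target ⇒ C8 acylation and C3 desilylation, preceded by hydroxyl-directed 1(10)-epoxidation of a macrocyclic homoallylic alcohol (the oxirane is the last ring).
2. Key disconnection C7–C8: the ten-membered carbocycle is closed by SmI2 ketyl-radical addition of a C8 aldehyde to C7 of a 3-(phenylsulfonylmethyl)butenolide; loss of PhSO2 in the same event unveils the 11(13)-methylene and sets C7 and C8.
3. Seco-aldehyde ⇒ C3–C4 Ni/Cr alkenylation joining a (Z)-iodoalkenyl butenolide to a (Z)-β,γ-unsaturated hydroxy aldehyde.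
4. Butenolide (first ring) ⇒ ring-closing metathesis of a sulfonylmethyl acrylate of an (R)-divinyl carbinol made from (Z)-3-iodobut-2-en-1-ol; hydroxy aldehyde ⇒ Birch reduction and enol-ether ozonolysis of p-cresol methyl ether, the ring fixing the Z olefin.
5. Ring order: γ-lactone → ten-membered carbocycle → oxirane.

Assumption: germacrane numbering (C1–C15, lactone carbonyl C12) is used for positions throughout, and (2Z)-3-iodobut-2-en-1-ol is taken as a catalogue compound.

**Route**

Step 1
Reactants: 1 4-methylphenol (p-cresol)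
Product: 2 1-methoxy-4-methylbenzene
Conditions: MeI, K2CO3, acetone, reflux
Reagents that add atoms: iodomethane CI
Why: Williamson etherification of the phenoxide gives the anisole needed for Birch reduction, which the free phenoxide would resist.

Step 2
Reactants: 2 1-methoxy-4-methylbenzene
Product: 3 1-methoxy-4-methylcyclohexa-1,4-diene
Conditions: Li, NH3 (l), t-BuOH, THF, −78 to −33 °C
Reagents that add atoms: none
Why: Birch reduction leaves both donor substituents on sp2 carbons, so the ring holds the future C1=C10 olefin in the cis (Z) geometry.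

Step 3
Reactants: 3 1-methoxy-4-methylcyclohexa-1,4-diene
Product: 5 methyl (3Z)-6-hydroxy-4-methylhex-3-enoate, via aldehyde ester 4 (not isolated)
Conditions: O3 (1.0 equiv), CH2Cl2/MeOH, pyridine (trace), −78 °C; Me2S; then NaBH4, 0 °C
Reagents that add atoms: ozone [O-][O+]=O
Why: Ozonolysis cleaves the electron-rich enol-ether double bond selectively (ester at C3, aldehyde at C8) and borohydride reduces only the aldehyde; the Z geometry comes from the ring.

Step 4
Reactants: 5 methyl (3Z)-6-hydroxy-4-methylhex-3-enoate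
Product: 6 (3Z)-6-hydroxy-4-methylhex-3-enal
Conditions: iBu2AlH (2.2 equiv), CH2Cl2, −78 °C; aq. potassium sodium tartrate; used crude
Reagents that add atoms: none
Why: Partial ester reduction stops at the aldehyde because the tetrahedral aluminate is stable at −78 °C (the first equivalent only deprotonates the hydroxyl).

Step 5
Reactants: 7 (2Z)-3-iodobut-2-en-1-ol
Product: 8 (2Z)-3-iodobut-2-enal
Conditions: MnO2, CH2Cl2, rt, dark
Reagents that add atoms: none
Why: Neutral, heterogeneous allylic oxidation with activated MnO2 preserves the Z iodoalkene.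

Step 6
Reactants: 8 (2Z)-3-iodobut-2-enal; 9 vinylmagnesium bromide
Product: 10 (3R,4Z)-5-iodohexa-1,4-dien-3-ol
Conditions: 9 (2.4 equiv), ZnCl2 (1.2 equiv), THF, 0 °C; 1,4-dioxane, filter; (+)-MIB (10 mol%), toluene, −20 °C, then 8
Reagents that add atoms: none
Why: Amino-alcohol-catalysed enantioselective addition of divinylzinc to an aldehyde (Oppolzer/Walsh type); the (+)-ligand sends vinyl to the Re face and sets the R carbinol that becomes C6.

Step 7
Reactants: 11 2-(bromomethyl)prop-2-enoic acid
Product: 12 2-[(phenylsulfonyl)methyl]prop-2-enoic acid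
Conditions: PhSO2Na, MeOH, reflux
Reagents that add atoms: sodium benzenesulfinate [Na+].[O-]S(=O)c1ccccc1
Why: S-alkylation of the sulfinate by the allylic bromide (direct or allylic displacement gives the same product) installs the radical leaving group.

Step 8
Reactants: 10 (3R,4Z)-5-iodohexa-1,4-dien-3-ol; 12 2-[(phenylsulfonyl)methyl]prop-2-enoic acid
Product: 13 (3R,4Z)-5-iodohexa-1,4-dien-3-yl 2-[(phenylsulfonyl)methyl]prop-2-enoate
Conditions: DCC, DMAP (5 mol%), CH2Cl2, −20 to 0 °C
Reagents that add atoms: none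
Why: Steglich esterification acylates the carbinol oxygen with retention at the stereocentre.

Step 9
Reactants: 13 (3R,4Z)-5-iodohexa-1,4-dien-3-yl 2-[(phenylsulfonyl)methyl]prop-2-enoate
Product: 14 (5R)-5-[(1Z)-2-iodoprop-1-en-1-yl]-3-[(phenylsulfonyl)methyl]furan-2(5H)-one
Conditions: second-generation Hoveyda–Grubbs catalyst (5 mol%), toluene (0.005 M), 80 °C
Reagents that add atoms: none
Why: Ring-closing metathesis joins the vinyl group and the 1,1-disubstituted acrylate to form the butenolide (first ring); the hindered trisubstituted iodoalkene is inert and the stereocentre is untouched.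

Step 10
Reactants: 14 (5R)-5-[(1Z)-2-iodoprop-1-en-1-yl]-3-[(phenylsulfonyl)methyl]furan-2(5H)-one; 6 (3Z)-6-hydroxy-4-methylhex-3-enal
Product: 16 (5S)-5-[(1Z,3S,5Z)-2,6-dimethyl-3,8-bis(triethylsilyloxy)octa-1,5-dien-1-yl]-3-[(phenylsulfonyl)methyl]furan-2(5H)-one, via diol 15 (not isolated)
Conditions: CrCl2 (4 equiv), NiCl2 (2 mol%), Kishi-type chiral oxazoline–sulfonamide ligand (4.4 equiv), Et3N, THF, rt; then imidazole, Et3SiCl, 0 °C
Reagents that add atoms: chlorotriethylsilane CC[Si](Cl)(CC)CC
Why: Nozaki–Hiyama–Kishi alkenylation: the alkenyl species of trivalent chromium adds only to the aldehyde with retention of olefin geometry, the ligand antipode that directs attack to the Re face sets 3S, and both hydroxyls are silylated in the same flask.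

Step 11
Reactants: 16 (5S)-5-[(1Z,3S,5Z)-2,6-dimethyl-3,8-bis(triethylsilyloxy)octa-1,5-dien-1-yl]-3-[(phenylsulfonyl)methyl]furan-2(5H)-one
Product: 17 (3Z,6S,7Z)-3,7-dimethyl-8-[(2S)-5-oxo-4-[(phenylsulfonyl)methyl]-2,5-dihydrofuran-2-yl]-6-(triethylsilyloxy)octa-3,7-dienal
Conditions: (COCl)2, DMSO, CH2Cl2, −78 to −40 °C; iPr2NEt, −78 to −20 °C; used at once
Reagents that add atoms: none
Why: Swern conditions convert a primary triethylsilyl ether directly into the aldehyde while the secondary one survives, and the low temperature keeps the β,γ-unsaturated aldehyde from conjugating.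

Step 12
Reactants: 17 (3Z,6S,7Z)-3,7-dimethyl-8-[(2S)-5-oxo-4-[(phenylsulfonyl)methyl]-2,5-dihydrofuran-2-yl]-6-(triethylsilyloxy)octa-3,7-dienal
Product: 18 (1(10)Z,3S,4Z,6S,7S,8R)-8-hydroxy-3-(triethylsilyloxy)germacra-1(10),4,11(13)-trien-12,6-olide
Conditions: SmI2 (2.3 equiv, 0.1 M in THF, syringe pump 3 h), 17 at 0.002 M in THF, −78 to −30 °C; aq. NH4Cl
Reagents that add atoms: none
Why: Proposed new method: SmI2 reduces the aldehyde to a samarium ketyl radical that closes the ten-membered ring by 10-exo attack on C7 (the β-carbon of the unsaturated lactone), and the resulting C11 radical (or its samarium enolate after a second electron transfer) expels benzenesulfinate to unveil the 11(13)-methylene; attack anti to the C6 side chain should give the trans lactone (7S), and a closed arrangement with the samarium-bound oxygen anti to C6 beside the sulfonylmethyl arm, C9 anti to C11 and H8 over the lactone should give 8R, the two Z olefins pre-folding the chain; the closest known reactions are SmI2 ketyl–olefin additions of aldehydes to acrylates and butenolides (Fukuzawa/Molander type) and radical addition–fragmentation of allyl sulfones.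

Step 13
Reactants: 18 (1(10)Z,3S,4Z,6S,7S,8R)-8-hydroxy-3-(triethylsilyloxy)germacra-1(10),4,11(13)-trien-12,6-olide
Product: 19 (1R,3S,4Z,6S,7S,8R,10S)-1,10-epoxy-8-hydroxy-3-(triethylsilyloxy)germacra-4,11(13)-dien-12,6-olide
Conditions: VO(acac)2 (5 mol%), t-BuOOH (1.5 equiv, decane), CH2Cl2, 0 °C to rt
Reagents that add atoms: tert-butyl hydroperoxide CC(C)(C)OO
Why: Hydroxyl-directed vanadium epoxidation of a homoallylic alcohol (Sharpless–Michaelson/Mihelich type): the vanadate ester of the C8 hydroxyl reaches only the 1(10)-olefin face on its own side of the ring, giving the cis-epoxide syn to O8 (1R,10S), while the 4,5-olefin (no free hydroxyl, two allylic C–O bonds) and the electron-poor methylene lactone are left alone.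

Step 14
Reactants: 19 (1R,3S,4Z,6S,7S,8R,10S)-1,10-epoxy-8-hydroxy-3-(triethylsilyloxy)germacra-4,11(13)-dien-12,6-olide; 20 2-methylpropanoyl chloride
Product: 22 (1R,3S,4Z,6S,7S,8R,10S)-1,10-epoxy-3-hydroxy-8-(2-methylpropanoyloxy)germacra-4,11(13)-dien-12,6-olide (CNP0261225.1), via silylated ester 21 (not isolated)
Conditions: 20, pyridine, DMAP (cat.), CH2Cl2, 0 °C; MeOH quench; then HF·pyridine, THF, 0 °C
Reagents that add atoms: none
Why: Acylation of the only free hydroxyl occurs with retention at C8, and pyridine-buffered fluoride then removes the triethylsilyl group without opening the epoxide or adding to the methylene lactone.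

**Compound list**
1 | 4-methylphenol (p-cresol) | Cc1ccc(O)cc1 | starting material
2 | 1-methoxy-4-methylbenzene | COc1ccc(C)cc1 | intermediate
3 | 1-methoxy-4-methylcyclohexa-1,4-diene | COC1=CCC(C)=CC1 | intermediate
4 | methyl (3Z)-4-methyl-6-oxohex-3-enoate | COC(=O)C/C=C(/C)CC=O | intermediate (not isolated)
5 | methyl (3Z)-6-hydroxy-4-methylhex-3-enoate | COC(=O)C/C=C(/C)CCO | intermediate
6 | (3Z)-6-hydroxy-4-methylhex-3-enal | O=CC/C=C(/C)CCO | intermediate
7 | (2Z)-3-iodobut-2-en-1-ol | OC/C=C(/C)I | starting material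
8 | (2Z)-3-iodobut-2-enal | O=C/C=C(/C)I | intermediate
9 | vinylmagnesium bromide | C=C[Mg]Br | starting material
10 | (3R,4Z)-5-iodohexa-1,4-dien-3-ol | O[C@H](C=C)/C=C(/C)I | intermediate
11 | 2-(bromomethyl)prop-2-enoic acid | C=C(CBr)C(=O)O | starting material
12 | 2-[(phenylsulfonyl)methyl]prop-2-enoic acid | C=C(CS(=O)(=O)c1ccccc1)C(=O)O | intermediate
13 | (3R,4Z)-5-iodohexa-1,4-dien-3-yl 2-[(phenylsulfonyl)methyl]prop-2-enoate | C=C(CS(=O)(=O)c1ccccc1)C(=O)O[C@H](C=C)/C=C(/C)I | intermediate
14 | (5R)-5-[(1Z)-2-iodoprop-1-en-1-yl]-3-[(phenylsulfonyl)methyl]furan-2(5H)-one | O=C1O[C@@H](/C=C(/C)I)C=C1CS(=O)(=O)c1ccccc1 | intermediate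
15 | (5S)-5-[(1Z,3S,5Z)-3,8-dihydroxy-2,6-dimethylocta-1,5-dien-1-yl]-3-[(phenylsulfonyl)methyl]furan-2(5H)-one | O=C1O[C@@H](/C=C(/C)[C@@H](O)C/C=C(/C)CCO)C=C1CS(=O)(=O)c1ccccc1 | intermediate (not isolated)
16 | (5S)-5-[(1Z,3S,5Z)-2,6-dimethyl-3,8-bis(triethylsilyloxy)octa-1,5-dien-1-yl]-3-[(phenylsulfonyl)methyl]furan-2(5H)-one | O=C1O[C@@H](/C=C(/C)[C@@H](O[Si](CC)(CC)CC)C/C=C(/C)CCO[Si](CC)(CC)CC)C=C1CS(=O)(=O)c1ccccc1 | intermediate
17 | (3Z,6S,7Z)-3,7-dimethyl-8-[(2S)-5-oxo-4-[(phenylsulfonyl)methyl]-2,5-dihydrofuran-2-yl]-6-(triethylsilyloxy)octa-3,7-dienal | O=C1O[C@@H](/C=C(/C)[C@@H](O[Si](CC)(CC)CC)C/C=C(/C)CC=O)C=C1CS(=O)(=O)c1ccccc1 | intermediate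
18 | (1(10)Z,3S,4Z,6S,7S,8R)-8-hydroxy-3-(triethylsilyloxy)germacra-1(10),4,11(13)-trien-12,6-olide (ten-membered carbocycle trans-fused to the α-methylene-γ-lactone) | C=C1C(=O)O[C@H]2/C=C(/C)[C@@H](O[Si](CC)(CC)CC)C/C=C(/C)C[C@@H](O)[C@H]12 | intermediate
19 | (1R,3S,4Z,6S,7S,8R,10S)-1,10-epoxy-8-hydroxy-3-(triethylsilyloxy)germacra-4,11(13)-dien-12,6-olide | C=C1C(=O)O[C@H]2/C=C(/C)[C@@H](O[Si](CC)(CC)CC)C[C@H]3O[C@@]3(C)C[C@@H](O)[C@H]12 | intermediate
20 | 2-methylpropanoyl chloride | CC(C)C(=O)Cl | starting material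
21 | 3-O-triethylsilyl ether of 22 | C=C1C(=O)O[C@H]2/C=C(/C)[C@@H](O[Si](CC)(CC)CC)C[C@H]3O[C@@]3(C)C[C@@H](OC(=O)C(C)C)[C@H]12 | intermediate (not isolated)
22 | (1R,3S,4Z,6S,7S,8R,10S)-1,10-epoxy-3-hydroxy-8-(2-methylpropanoyloxy)germacra-4,11(13)-dien-12,6-olide | C=C1C(=O)O[C@H]2/C=C(/C)[C@@H](O)C[C@H]3O[C@@]3(C)C[C@@H](OC(=O)C(C)C)[C@H]12 | target

**Totals and risks**
Total step count: 14. Longest linear sequence: 9 steps (1 → 22 through steps 1–4 and 10–14, or 7 → 22 through steps 5, 6 and 8–14).

Most likely to fail, first: step 12. A ten-membered radical ring closure competes with pinacol coupling, simple aldehyde reduction and reduction of the unsaturated lactone, and the C8 configuration rests on a transition-state argument. Fallback: set out from 17 and close the same bond by a polar, closed-transition-state allylation. Pd(PPh3)4 (5 mol%) and Et2Zn in dilute THF turn the allylic sulfone into the allyl(ethyl)zinc species F1. F1 adds through C7 to the C8 aldehyde in a six-membered chair, the lactone ring fixing the crotyl-type geometry that leads to the 7S,8R adduct, and the route is rejoined at 18.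

Second: step 10. The Ni/Cr coupling must set C3 by ligand control on a hindered (Z)-iodoalkene. Zerovalent nickel could also attack the allylic sulfone, and the base-sensitive γ-hydrogen of the butenolide is exposed to amine. Fallback: set out from 14 and 6 and run the CrCl2/NiCl2 coupling without chiral ligand to the C3-epimeric diol mixture F2. Oxidise only the allylic carbinol with MnO2 to the enone F3, then reduce with (R)-2-methyl-CBS-oxazaborolidine and catecholborane at −78 °C to give 15 with 3S set by the reagent. Silylation (Et3SiCl, imidazole) rejoins the route at 16.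

Third: step 13. The face of the 1(10)-olefin that is epoxidised depends on the macrocycle conformation and on the C8 hydroxyl actually reaching it. Fallback: set out from 16 and install the epoxide before ring closure under reagent control. Shi epoxidation (D-fructose-derived ketone, KHSO5, NaHCO3-buffered MeCN/dimethoxymethane/water, 0 °C) should attack the electron-rich 1(10)-olefin and give the (1R,10S)-epoxy bis-silyl ether F4. Swern oxidation as in step 11 gives the epoxy aldehyde F5, and the SmI2 ring closure of step 12 then delivers 19 directly, where the route is rejoined.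

**Further compounds**
F1 | step 12 | allyl(ethyl)zinc species derived from 17 (zinc on C13) | O=C1O[C@@H](/C=C(/C)[C@@H](O[Si](CC)(CC)CC)C/C=C(/C)CC=O)C=C1C[Zn]CC
F2 | step 10 | C3-epimeric mixture of diol 15 | O=C1O[C@@H](/C=C(/C)C(O)C/C=C(/C)CCO)C=C1CS(=O)(=O)c1ccccc1
F3 | step 10 | (5S)-5-[(1Z,5Z)-8-hydroxy-2,6-dimethyl-3-oxoocta-1,5-dien-1-yl]-3-[(phenylsulfonyl)methyl]furan-2(5H)-one | O=C1O[C@@H](/C=C(/C)C(=O)C/C=C(/C)CCO)C=C1CS(=O)(=O)c1ccccc1
F4 | step 13 | (1R,10S)-1,10-epoxide of 16 | O=C1O[C@@H](/C=C(/C)[C@@H](O[Si](CC)(CC)CC)C[C@H]2O[C@@]2(C)CCO[Si](CC)(CC)CC)C=C1CS(=O)(=O)c1ccccc1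
F5 | step 13 | (1R,10S)-1,10-epoxide of 17 | O=C1O[C@@H](/C=C(/C)[C@@H](O[Si](CC)(CC)CC)C[C@H]2O[C@@]2(C)CC=O)C=C1CS(=O)(=O)c1ccccc1
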